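The isoflavone is cut at the two bonds joining ring A to ring C, C8a–O1 and C4a–C4. In ring A the carbonyl carbon C4 sits on C4a and the pyranone oxygen O1 on adjacent C8a, an ortho acyl/oxygen pair that maps onto an aryne (C4a≡C8a) inserting into the C(=O)–OH bond of the ring B arylacetic acid. One operation thus delivers the 2-hydroxydeoxybenzoin containing every skeletal atom but C2. The aryne is released from an ortho-silylaryl triflate derived from symmetric 3,5-dimethoxy-4-prenylphenol; its C5 methoxy group orients the insertion. One-carbon ring closure, MOM removal and chelation-controlled 5-O-demethylation finish the route.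

Key step: step 8

Remark: ring A positions of all intermediates are given in the isoflavone numbering of the target (O1, C4, C4a, C5 to C8, C8a); prenyl means 3-methylbut-2-enyl and MOM means methoxymethyl.

Step 1
Reactants: 1 3,5-dimethoxyphenol
Product: 2 (3,5-dimethoxyphenoxy)tri(propan-2-yl)silane
Conditions: TIPSCl, imidazole, DMF, rt
Reagents that add atoms: chlorotri(propan-2-yl)silane, CC(C)[Si](Cl)(C(C)C)C(C)C
Why: Standard O-silylation of a phenol; the bulky triisopropylsilyl ether is a poor lithium-directing group and shields the two positions next to it, which prepares the site-selective metalation of step 2.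

Step 2
Reactants: 2 (3,5-dimethoxyphenoxy)tri(propan-2-yl)silane; 3 prenyl bromide (1-bromo-3-methylbut-2-ene)
Product: 5 [3,5-dimethoxy-4-(3-methylbut-2-enyl)phenoxy]tri(propan-2-yl)silane, via aryllithium 4 (not isolated)
Conditions: n-BuLi, THF, 0 °C → rt; then CuBr·SMe2 (10 mol%), 3, −78 °C → rt
Reagents that add atoms: none
Why: Directed ortho-metalation puts lithium on the carbon between the two methoxy groups, the only site with two cooperating donors and no silyl shielding, and copper-assisted allylic substitution at the primary carbon of the bromide should give the linear prenyl arene.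

Step 3
Reactants: 5 [3,5-dimethoxy-4-(3-methylbut-2-enyl)phenoxy]tri(propan-2-yl)silane
Product: 6 3,5-dimethoxy-4-(3-methylbut-2-enyl)phenol
Conditions: TBAF, AcOH, THF, 0 °C → rt
Reagents that add atoms: none
Why: Fluoride-induced cleavage of the aryl silyl ether (desilylation), buffered with acetic acid so that the prenyl group and the methyl ethers are not touched.

Step 4
Reactants: 6 3,5-dimethoxy-4-(3-methylbut-2-enyl)phenol
Product: 7 3,5-dimethoxy-4-(3-methylbut-2-enyl)phenyl N-(propan-2-yl)carbamate
Conditions: i-PrNCO, Et3N (cat.), CH2Cl2, rt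
Reagents that add atoms: isopropyl isocyanate (2-isocyanatopropane), CC(C)N=C=O
Why: Base-catalysed addition of the phenol to the isocyanate (carbamoylation) installs a strong ortho-directing group that can later be removed under mild basic conditions.

Step 5
Reactants: 7 3,5-dimethoxy-4-(3-methylbut-2-enyl)phenyl N-(propan-2-yl)carbamate
Product: 11 3,5-dimethoxy-4-(3-methylbut-2-enyl)-2-(trimethylsilyl)phenyl N-(propan-2-yl)carbamate, via N-silyl carbamate 8 (not isolated), via ortho-lithiated carbamate 9 (not isolated), via C-silylated N-silyl carbamate 10 (not isolated)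
Conditions: TBSOTf, TMEDA, Et2O, 0 °C → rt; then n-BuLi, TMEDA, −78 °C; then TMSCl, −78 °C → rt; aq NaHSO4 work-up
Reagents that add atoms: chlorotrimethylsilane, C[Si](C)(C)Cl
Why: Carbamate-directed ortho-metalation after transient N-silylation of the N–H: the two ring positions ortho to the carbamate are equivalent in the symmetric substrate and are activated by both the carbamate and a methoxy group, so lithiation there at −78 °C should outrun deprotonation of the benzylic–allylic CH2, and chlorotrimethylsilane traps the aryllithium before the N-silyl group is lost on acidic work-up.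

Step 6
Reactants: 11 3,5-dimethoxy-4-(3-methylbut-2-enyl)-2-(trimethylsilyl)phenyl N-(propan-2-yl)carbamate
Product: 13 3,5-dimethoxy-4-(3-methylbut-2-enyl)-2-(trimethylsilyl)phenyl trifluoromethanesulfonate, via silylphenol 12 (not isolated)
Conditions: DBU, Et2NH, MeCN, 40 °C; then PhNTf2, rt
Reagents that add atoms: N-phenylbis(trifluoromethanesulfonimide), O=S(=O)(N(c1ccccc1)S(=O)(=O)C(F)(F)F)C(F)(F)F
Why: Base-induced elimination of isopropyl isocyanate from the N–H carbamate (E1cB type, the isocyanate being scavenged by diethylamine) frees the phenoxide, which is triflated in the same pot by a mild triflyl donor, with no acid present that could protodesilylate the electron-rich arylsilane.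

Step 7
Reactants: 14 2,4-dihydroxyphenylacetic acid
Product: 16 2,4-bis(methoxymethoxy)phenylacetic acid, via MOM ester 15 (not isolated)
Conditions: MOMCl, i-Pr2NEt, CH2Cl2, 0 °C → rt; then LiOH, THF/MeOH/H2O, rt; cold dilute HCl to pH 4
Reagents that add atoms: chloromethyl methyl ether, COCCl; lithium hydroxide, [Li+].[OH-]
Why: O-alkylation protects both phenols as MOM acetals and also esterifies the carboxylate; the very labile MOM ester is then saponified by hydroxide (acyl–oxygen cleavage, so one carboxyl oxygen of 16 comes from hydroxide) while the aryl MOM ethers are stable to base.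

Step 8
Reactants: 13 3,5-dimethoxy-4-(3-methylbut-2-enyl)-2-(trimethylsilyl)phenyl trifluoromethanesulfonate; 16 2,4-bis(methoxymethoxy)phenylacetic acid
Product: 18 2-[2,4-bis(methoxymethoxy)phenyl]-1-[6-hydroxy-2,4-dimethoxy-3-(3-methylbut-2-enyl)phenyl]ethanone, via aryne 17 (not isolated)
Conditions: CsF (4 equiv), THF, 125 °C, sealed tube (13 limiting, 16 in slight excess)
Reagents that add atoms: none
Why: Fluoride attacks silicon of 13 and the resulting aryl anion expels triflate to give aryne 17; the carboxylate of 16 adds through oxygen to C8a, the aryl anion left at C4a attacks the neighbouring ester carbonyl, and the strained four-membered alkoxide opens to the C4 ketone and the C8a phenoxide, so the net result is insertion of the aryne into the C(=O)–O bond, with O1 of the target coming from the acid. The closest known reaction type is the fluoride-mediated insertion of arynes from 2-(trimethylsilyl)aryl triflates into carboxylic acids, which gives ortho-hydroxyaryl ketones. No ring is closed in the product (the four-membered ring is only a transient) and no stereocenter is formed. The step needs regioselectivity, oxygen at C8a and not at C4a, and this should be secured by the C5 methoxy group, whose inductive pull polarises the distorted triple bond so that the nucleophile enters at the distal carbon and the negative charge develops on C4a next to the C–O bond. It also needs acyl transfer to outrun protonation of the aryl anion, which is favoured in hot THF, where fluoride is released slowly and the acid is largely present as its sparingly soluble cesium salt. The fluoride conditions should leave the prenyl alkene, the methyl ethers and the MOM acetals untouched.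

Step 9
Reactants: 18 2-[2,4-bis(methoxymethoxy)phenyl]-1-[6-hydroxy-2,4-dimethoxy-3-(3-methylbut-2-enyl)phenyl]ethanone
Product: 20 3-[2,4-bis(methoxymethoxy)phenyl]-5,7-dimethoxy-6-(3-methylbut-2-enyl)chromen-4-one, via enaminone 19 (not isolated)
Conditions: Me2NCH(OMe)2, toluene, 95 °C
Reagents that add atoms: N,N-dimethylformamide dimethyl acetal, COC(OC)N(C)C
Why: Condensation of the activated methylene with the amide acetal gives an enaminone that supplies C2, and the ortho phenol closes ring C by 6-endo-trig oxa-Michael addition and loss of dimethylamine (the standard deoxybenzoin-to-isoflavone annulation), under non-acidic conditions that the prenyl and MOM groups tolerate.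

Step 10
Reactants: 20 3-[2,4-bis(methoxymethoxy)phenyl]-5,7-dimethoxy-6-(3-methylbut-2-enyl)chromen-4-one
Product: 21 3-(2,4-dihydroxyphenyl)-5,7-dimethoxy-6-(3-methylbut-2-enyl)chromen-4-one
Conditions: 3 M aq HCl, MeOH, 50 °C
Reagents that add atoms: none
Why: Acid-catalysed methanolysis of the two MOM acetals; at this stage both oxygens flanking the prenyl group (O5 and O7) are still methylated, so acid-induced chroman formation has no free phenol to use, and the aryl methyl ethers and the chromone are inert to dilute acid.

Step 11
Reactants: 21 3-(2,4-dihydroxyphenyl)-5,7-dimethoxy-6-(3-methylbut-2-enyl)chromen-4-one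
Product: 22 7-O-methylluteone, 3-(2,4-dihydroxyphenyl)-5-hydroxy-7-methoxy-6-(3-methylbut-2-enyl)chromen-4-one
Conditions: MgI2·OEt2 (5 equiv), THF/toluene, 60 °C; cold dilute aq HCl work-up
Reagents that add atoms: none
Why: Chelation-controlled ether cleavage: magnesium bridges the C4 carbonyl oxygen and O5 in a six-membered chelate, which activates only the peri 5-O-methyl group for SN2 demethylation by iodide, whereas the 7-methoxy group cannot chelate and the mild Lewis acid should leave the prenyl alkene alone.

Compound list
1 | 3,5-dimethoxyphenol | COc1cc(O)cc(OC)c1 | starting material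
2 | (3,5-dimethoxyphenoxy)tri(propan-2-yl)silane | COc1cc(O[Si](C(C)C)(C(C)C)C(C)C)cc(OC)c1 | intermediate
3 | prenyl bromide (1-bromo-3-methylbut-2-ene) | CC(C)=CCBr | starting material
4 | [2,6-dimethoxy-4-(tri(propan-2-yl)silyloxy)phenyl]lithium | [Li]c1c(OC)cc(O[Si](C(C)C)(C(C)C)C(C)C)cc1OC | intermediate
5 | [3,5-dimethoxy-4-(3-methylbut-2-enyl)phenoxy]tri(propan-2-yl)silane | COc1cc(O[Si](C(C)C)(C(C)C)C(C)C)cc(OC)c1CC=C(C)C | intermediate
6 | 3,5-dimethoxy-4-(3-methylbut-2-enyl)phenol | COc1cc(O)cc(OC)c1CC=C(C)C | intermediate
7 | 3,5-dimethoxy-4-(3-methylbut-2-enyl)phenyl N-(propan-2-yl)carbamate | COc1cc(OC(=O)NC(C)C)cc(OC)c1CC=C(C)C | intermediate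
8 | 3,5-dimethoxy-4-(3-methylbut-2-enyl)phenyl N-(tert-butyldimethylsilyl)-N-(propan-2-yl)carbamate | COc1cc(OC(=O)N(C(C)C)[Si](C)(C)C(C)(C)C)cc(OC)c1CC=C(C)C | intermediate
9 | 2-lithio derivative of 8 (lithium on the ring carbon between the carbamate oxygen and a methoxy group) | [Li]c1c(OC(=O)N(C(C)C)[Si](C)(C)C(C)(C)C)cc(OC)c(CC=C(C)C)c1OC | intermediate
10 | 3,5-dimethoxy-4-(3-methylbut-2-enyl)-2-(trimethylsilyl)phenyl N-(tert-butyldimethylsilyl)-N-(propan-2-yl)carbamate | COc1cc(OC(=O)N(C(C)C)[Si](C)(C)C(C)(C)C)c([Si](C)(C)C)c(OC)c1CC=C(C)C | intermediate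
11 | 3,5-dimethoxy-4-(3-methylbut-2-enyl)-2-(trimethylsilyl)phenyl N-(propan-2-yl)carbamate | COc1cc(OC(=O)NC(C)C)c([Si](C)(C)C)c(OC)c1CC=C(C)C | intermediate
12 | 3,5-dimethoxy-4-(3-methylbut-2-enyl)-2-(trimethylsilyl)phenol | COc1cc(O)c([Si](C)(C)C)c(OC)c1CC=C(C)C | intermediate
13 | 3,5-dimethoxy-4-(3-methylbut-2-enyl)-2-(trimethylsilyl)phenyl trifluoromethanesulfonate | COc1cc(OS(=O)(=O)C(F)(F)F)c([Si](C)(C)C)c(OC)c1CC=C(C)C | intermediate
14 | 2,4-dihydroxyphenylacetic acid | OC(=O)Cc1ccc(O)cc1O | starting material
15 | methoxymethyl 2,4-bis(methoxymethoxy)phenylacetate | COCOC(=O)Cc1ccc(OCOC)cc1OCOC | intermediate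
16 | 2,4-bis(methoxymethoxy)phenylacetic acid | COCOc1ccc(CC(=O)O)c(OCOC)c1 | intermediate
17 | 1,2-didehydro-3,5-dimethoxy-4-(3-methylbut-2-enyl)benzene (ring A aryne, C4a≡C8a) | COC1=CC#CC(OC)=C1CC=C(C)C | intermediate
18 | 2-[2,4-bis(methoxymethoxy)phenyl]-1-[6-hydroxy-2,4-dimethoxy-3-(3-methylbut-2-enyl)phenyl]ethanone | COCOc1ccc(CC(=O)c2c(O)cc(OC)c(CC=C(C)C)c2OC)c(OCOC)c1 | intermediate
19 | 2-[2,4-bis(methoxymethoxy)phenyl]-3-(dimethylamino)-1-[6-hydroxy-2,4-dimethoxy-3-(3-methylbut-2-enyl)phenyl]prop-2-en-1-one (alkene geometry immaterial) | COCOc1ccc(C(=CN(C)C)C(=O)c2c(O)cc(OC)c(CC=C(C)C)c2OC)c(OCOC)c1 | intermediate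
20 | 3-[2,4-bis(methoxymethoxy)phenyl]-5,7-dimethoxy-6-(3-methylbut-2-enyl)chromen-4-one | COCOc1ccc(-c2coc3cc(OC)c(CC=C(C)C)c(OC)c3c2=O)c(OCOC)c1 | intermediate
21 | 3-(2,4-dihydroxyphenyl)-5,7-dimethoxy-6-(3-methylbut-2-enyl)chromen-4-one | COc1cc2occ(-c3ccc(O)cc3O)c(=O)c2c(OC)c1CC=C(C)C | intermediate
22 | 7-O-methylluteone, 3-(2,4-dihydroxyphenyl)-5-hydroxy-7-methoxy-6-(3-methylbut-2-enyl)chromen-4-one | COc1cc2occ(-c3ccc(O)cc3O)c(=O)c2c(O)c1CC=C(C)C | target

Total step count: 11 steps.
Longest linear sequence: 10 steps (steps 1 to 6 and 8 to 11, from 3,5-dimethoxyphenol); step 7 is a one-step side branch.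

Steps most likely to fail

Step 8 (aryne insertion). The aryl anion at C4a may be protonated before it reaches the carbonyl group, which would stop the reaction at the O-aryl ester, and the phenoxide or the enolate of the product may add to further aryne. Fallback by organolithium acylation: the route is left at carbamate 7, which is converted as in step 5 into the ortho-lithiated N-silyl carbamate 9. Instead of chlorotrimethylsilane, 9 is treated at −78 °C with the Weinreb amide N-methoxy-N-methyl-2-[2,4-bis(methoxymethoxy)phenyl]acetamide F1, prepared from acid 16 with carbonyldiimidazole and MeNH(OMe)·HCl. Aqueous NaHSO4 work-up releases the ketone and removes the N-silyl group to give 2-{[2,4-bis(methoxymethoxy)phenyl]acetyl}-3,5-dimethoxy-4-(3-methylbut-2-enyl)phenyl N-(propan-2-yl)carbamate F2. Cleavage of the carbamate with DBU and Et2NH in MeCN then gives deoxybenzoin 18, where the route is rejoined.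

Step 5 (ortho-silylation). Deprotonation of the doubly activated benzylic–allylic CH2 group, or attack of the base on incompletely N-silylated carbamate, may compete with ring metalation. Fallback by halogen–lithium exchange and retro-Brook rearrangement: the route is left at phenol 6, which is iodinated at one of its two equivalent free positions next to the hydroxyl group (I2, NaHCO3, THF/H2O, 0 °C) to give 2-iodo-3,5-dimethoxy-4-(3-methylbut-2-enyl)phenol F3. Silylation with hexamethyldisilazane gives [2-iodo-3,5-dimethoxy-4-(3-methylbut-2-enyl)phenoxy]trimethylsilane F4. With n-BuLi in THF at −78 °C, iodine–lithium exchange should be much faster than any C–H deprotonation; the silyl group then migrates from oxygen to carbon, and the resulting lithium salt of 12 is trapped with Tf2O to give triflate 13, where the route is rejoined.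

Step 2 (lithiation and prenylation). Attack at the tertiary end of the allylic bromide (allylic transposition), bromine–lithium exchange followed by homocoupling, or incomplete metalation may erode this step. Fallback by allylation and olefin cross-metathesis: the route is left at silyl ether 2, whose aryllithium 4 is quenched with allyl bromide, for which both modes of allylic substitution give the same product, to give (4-allyl-3,5-dimethoxyphenoxy)tri(propan-2-yl)silane F5. Cross-metathesis with excess 2-methylbut-2-ene and the second-generation Grubbs catalyst (H2IMes)(PCy3)Cl2Ru=CHPh in CH2Cl2 at 40 °C turns the allyl into the prenyl group and gives 5, where the route is rejoined.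

Further compounds
F1 | step 8 | N-methoxy-N-methyl-2-[2,4-bis(methoxymethoxy)phenyl]acetamide | COCOc1ccc(CC(=O)N(C)OC)c(OCOC)c1
F2 | step 8 | 2-{[2,4-bis(methoxymethoxy)phenyl]acetyl}-3,5-dimethoxy-4-(3-methylbut-2-enyl)phenyl N-(propan-2-yl)carbamate | COCOc1ccc(CC(=O)c2c(OC(=O)NC(C)C)cc(OC)c(CC=C(C)C)c2OC)c(OCOC)c1
F3 | step 5 | 2-iodo-3,5-dimethoxy-4-(3-methylbut-2-enyl)phenol | COc1cc(O)c(I)c(OC)c1CC=C(C)C
F4 | step 5 | [2-iodo-3,5-dimethoxy-4-(3-methylbut-2-enyl)phenoxy]trimethylsilane | COc1cc(O[Si](C)(C)C)c(I)c(OC)c1CC=C(C)C
F5 | step 2 | (4-allyl-3,5-dimethoxyphenoxy)tri(propan-2-yl)silane | C=CCc1c(OC)cc(O[Si](C(C)C)(C(C)C)C(C)C)cc1OC
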